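**Retrosynthetic overview**

1. Daucane numbering is used throughout: C1 quaternary fusion carbon (CH3), C2, C3, C4 (C–OH, i-Pr), C5 (fusion CH), C6 (CH–O), C7, C8(CH3)=C9, C10. β is the face of the C1 methyl group; "trinor" means the isopropyl group is absent.
2. The strategy rests on the five-membered ring C1–C2–C3–C4–C5. C4 carries oxygen and quaternary C1 is bonded to both C2 and C5, so this ring is taken back to a cyclopent-2-enone (C4=O, C2=C3) and opened at C1–C2 to a divinyl ketone C1=C5–C4(=O)–C3=C2–SiMe3 on the preformed seven-membered ring (C1, C5–C10).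
3. Ring order: the seven-membered ring first, by Birch reduction of 2,5-dimethylanisole and dibromocarbene one-carbon ring expansion to 2-bromo-3,6-dimethylcyclohepta-2,5-dienone. CBS reduction sets C6, on purpose epimeric to the target. The five-membered ring follows by silicon-directed Nazarov closure.
4. After the key step: conjugate reduction of C2=C3, i-Pr addition to C4 from the α face, inversion of C6 through the ketone by C4–OH-directed reduction, esterification with silyl-protected p-coumaric acid, desilylation.

Key step: step 10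

**Route**

Step 1
Reactants: 1 2,5-dimethylanisole
Product: 2 1-methoxy-2,5-dimethylcyclohexa-1,4-diene
Conditions: Li, liq. NH3, THF, t-BuOH, −78 to −33 °C; then H2O
Reagents that add atoms: none
Why: Birch reduction leaves the methoxy group and both methyl groups on sp2 carbons, which should give the skipped diene with a tetrasubstituted enol ether alkene and a trisubstituted alkene.

Step 2
Reactants: 2 1-methoxy-2,5-dimethylcyclohexa-1,4-diene
Product: 3 7,7-dibromo-1-methoxy-3,6-dimethylbicyclo[4.1.0]hept-3-ene (racemic, cis-fused cyclopropane)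
Conditions: CHBr3 (1.05 equiv), KOt-Bu, pentane, −20 to 0 °C
Reagents that add atoms: bromoform, BrC(Br)Br
Why: Dibromocarbene from α-elimination is electrophilic and should cyclopropanate the electron-rich enol ether alkene in preference to the trisubstituted alkene (dihalocarbene [2+1] cycloaddition); both stereocentres are erased in step 3.

Step 3
Reactants: 3 7,7-dibromo-1-methoxy-3,6-dimethylbicyclo[4.1.0]hept-3-ene
Product: 4 2-bromo-3,6-dimethylcyclohepta-2,5-dien-1-one
Conditions: AgNO3, NaHCO3, acetone/H2O, 20 °C, dark
Reagents that add atoms: water, O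
Why: Silver-assisted loss of the endo bromide with disrotatory cyclopropyl-to-allyl cation opening, pushed by the methoxy group, and hydrolysis of the methyl oxocarbenium ion should give the ring-expanded α-bromo enone (dihalocyclopropane one-carbon ring expansion); the buffer and room temperature are chosen so that 4 does not enolise towards a tropone.

Step 4
Reactants: 4 2-bromo-3,6-dimethylcyclohepta-2,5-dien-1-one
Product: 5 (R)-2-bromo-3,6-dimethylcyclohepta-2,5-dien-1-ol
Conditions: (S)-2-methyl-CBS-oxazaborolidine (0.2 equiv), catecholborane (1.5 equiv), toluene, −78 °C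
Reagents that add atoms: none
Why: Corey–Bakshi–Shibata reduction in which the α-bromovinyl group acts as the large substituent, so the (S)-catalyst should give the (R)-alcohol (C6, epimeric to the target by design); catecholborane at −78 °C does not hydroborate the trisubstituted alkene.

Step 5
Reactants: 5 (R)-2-bromo-3,6-dimethylcyclohepta-2,5-dien-1-ol
Product: 6 (R)-[(2-bromo-3,6-dimethylcyclohepta-2,5-dien-1-yl)oxy]triisopropylsilane
Conditions: i-Pr3SiOTf, 2,6-lutidine, CH2Cl2, 0 °C
Reagents that add atoms: triisopropylsilyl triflate, CC(C)[Si](OS(=O)(=O)C(F)(F)F)(C(C)C)C(C)C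
Why: Standard silylation of a secondary allylic alcohol with a silyl triflate; the triisopropylsilyl group is chosen because it is bulky, non-chelating and should survive FeCl3 in step 10.

Step 6
Reactants: 7 3-(trimethylsilyl)prop-2-yn-1-ol
Product: 8 (E)-3-(trimethylsilyl)prop-2-en-1-ol
Conditions: NaAlH2(OCH2CH2OCH3)2, Et2O, 0 to 20 °C; then H2O
Reagents that add atoms: none
Why: Alkoxide-directed trans-hydroalumination of the propargylic alcohol followed by protonolysis with retention should give the (E)-vinylsilane only.

Step 7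
Reactants: 8 (E)-3-(trimethylsilyl)prop-2-en-1-ol
Product: 9 (E)-3-(trimethylsilyl)prop-2-enal
Conditions: MnO2, CH2Cl2, 20 °C
Reagents that add atoms: none
Why: MnO2 oxidation of an allylic alcohol to the enal, which leaves the vinylsilane and its E geometry untouched; the volatile aldehyde is used as a solution.

Step 8
Reactants: 6 (R)-[(2-bromo-3,6-dimethylcyclohepta-2,5-dien-1-yl)oxy]triisopropylsilane; 9 (E)-3-(trimethylsilyl)prop-2-enal
Product: 11 (E)-1-[(7R)-2,5-dimethyl-7-(triisopropylsilyloxy)cyclohepta-1,4-dien-1-yl]-3-(trimethylsilyl)prop-2-en-1-ol (both carbinol epimers), via vinyllithium 10 (not isolated)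
Conditions: t-BuLi (2.05 equiv), Et2O, −78 °C; then 9, −78 °C; then H2O
Reagents that add atoms: none
Why: Bromine–lithium exchange at −78 °C is faster than deprotonation of the doubly allylic CH2, and the vinyllithium should add 1,2 to the unhindered enal to form C5–C4; the carbinol configuration is irrelevant because it is oxidised next.

Step 9
Reactants: 11 (E)-1-[(7R)-2,5-dimethyl-7-(triisopropylsilyloxy)cyclohepta-1,4-dien-1-yl]-3-(trimethylsilyl)prop-2-en-1-ol
Product: 12 (E)-1-[(7R)-2,5-dimethyl-7-(triisopropylsilyloxy)cyclohepta-1,4-dien-1-yl]-3-(trimethylsilyl)prop-2-en-1-one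
Conditions: MnO2, CH2Cl2, 20 °C
Reagents that add atoms: none
Why: MnO2 oxidation of the doubly allylic alcohol to the cross-conjugated dienone under neutral conditions, so that the skipped diene is not isomerised.

Step 10
Reactants: 12 (E)-1-[(7R)-2,5-dimethyl-7-(triisopropylsilyloxy)cyclohepta-1,4-dien-1-yl]-3-(trimethylsilyl)prop-2-en-1-one
Product: 14 (1S,5S,6R)-6-(triisopropylsilyloxy)-11,12,13-trinordauca-2,8-dien-4-one (trans-fused; 1-CH3 β; 5-H α; 6-OSi β), via dichloroiron dienolate 13 (not isolated)
Conditions: FeCl3 (1.1 equiv), CH2Cl2, −50 to −10 °C; then cold pH 7 buffer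
Reagents that add atoms: none
Why: FeCl3 binds the C4 carbonyl oxygen and the resulting hydroxypentadienyl cation over C1–C5–C4–C3–C2 should undergo thermal conrotatory 4π electrocyclisation (silicon-directed Nazarov cyclisation of a cycloalkenyl β-silylvinyl ketone, here onto a fully substituted terminus), which forms C1–C2 and closes the five-membered ring C1–C2–C3–C4–C5 onto the seven-membered ring. The β-silicon stabilises the cyclised oxyallyl cation at C3 and leaves as Me3SiCl, which fixes the alkene at C2=C3 and gives dienolate 13. The selectivity the step needs is the sense of conrotation, i.e. the face of C1 that bonds to C2: in the planar U-shaped cation the iron-bound oxygen on C4 eclipses C6, so 1,3-allylic strain should hold C6–H in the plane and the non-chelating silyloxy group perpendicular to it; because C7 and C10 must lie on one face for the seven-membered ring to stay closed, C10 rotates to the C7 side and the C1 methyl group ends up syn to the silyloxy group (1S). C5 is set on quench by kinetic protonation of 13 from the face opposite the C1 methyl and C6 silyloxy groups, which should give the trans ring fusion (5S); no equilibration is relied on, since the syn methyl/silyloxy arrangement may make the trans isomer the less stable one. Low temperature and the absence of protic acid are meant to spare the C8=C9 alkene, the doubly allylic C10 methylene and the silyl ether while the slower closure onto the fully substituted C1 takes place.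

Step 11
Reactants: 14 (1S,5S,6R)-6-(triisopropylsilyloxy)-11,12,13-trinordauca-2,8-dien-4-one
Product: 15 (1R,5S,6R)-6-(triisopropylsilyloxy)-11,12,13-trinordauc-8-en-4-one
Conditions: [(Ph3P)CuH]6 (0.25 equiv), H2O (3 equiv), benzene, 20 °C
Reagents that add atoms: none
Why: Conjugate reduction with the copper hydride hexamer delivers hydride to C2 and the copper enolate is protonated at C3, so C5 is not enolised, the β-silyloxy group is not eliminated and the trisubstituted C8=C9 alkene is left alone.

Step 12
Reactants: 15 (1R,5S,6R)-6-(triisopropylsilyloxy)-11,12,13-trinordauc-8-en-4-one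
Product: 16 (1R,4R,5S,6R)-6-(triisopropylsilyloxy)dauc-8-en-4-ol (4-OH β; 4-i-Pr α)
Conditions: i-PrMgCl, CeCl3 (anhydrous), THF, −78 to 0 °C; then H2O
Reagents that add atoms: isopropylmagnesium chloride, CC(C)[Mg]Cl
Why: Organocerium 1,2-addition, whose low basicity should suppress enolisation, β-hydride reduction and β-elimination of the silyloxy group; attack from the α face, opposite the C1 methyl and the C6 silyloxy group, sets C4 with the hydroxyl β.

Step 13
Reactants: 16 (1R,4R,5S,6R)-6-(triisopropylsilyloxy)dauc-8-en-4-ol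
Product: 17 (1R,4R,5S,6R)-dauc-8-ene-4,6-diol (4β,6β-diol)
Conditions: Bu4NF, THF, 50 °C
Reagents that add atoms: none
Why: Fluoride cleavage of the Si–O bond; the molecule has no base-sensitive group at this stage.

Step 14
Reactants: 17 (1R,4R,5S,6R)-dauc-8-ene-4,6-diol
Product: 18 (1R,4R,5R)-4-hydroxydauc-8-en-6-one (4-OH β; trans-fused)
Conditions: Dess–Martin periodinane, NaHCO3, CH2Cl2, 0 to 20 °C
Reagents that add atoms: none
Why: Dess–Martin oxidation of the secondary alcohol; the tertiary C4–OH cannot be oxidised, and the buffered neutral medium should avoid retro-aldol cleavage, dehydration, C5 epimerisation and conjugation of the β,γ-alkene.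

Step 15
Reactants: 18 (1R,4R,5R)-4-hydroxydauc-8-en-6-one
Product: 19 (1R,4R,5S,6S)-dauc-8-ene-4,6-diol (4β,6α-diol)
Conditions: Me4NBH(OAc)3, MeCN/AcOH (1:1), −30 to −20 °C
Reagents that add atoms: none
Why: Hydroxyl-directed (Evans–Saksena) reduction: the C4 hydroxyl exchanges an acetate on boron and delivers hydride through a six-membered transition state to the β face of C6, on which the 4β-oxygen lies, which should give the 6α-alcohol; the reagent is too weak to reduce the ketone without this delivery.

Step 16
Reactants: 20 p-coumaric acid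
Product: 22 (E)-3-[4-(tert-butyldimethylsilyloxy)phenyl]prop-2-enoic acid, via bis-silylated coumarate 21 (not isolated)
Conditions: t-BuMe2SiCl (2.3 equiv), imidazole, DMF, 20 °C; then AcOH/THF/H2O (3:1:1), 20 °C
Reagents that add atoms: tert-butyldimethylsilyl chloride, CC(C)(C)[Si](C)(C)Cl
Why: Silylation of phenol and acid followed by hydrolysis of the far more labile silyl ester, which leaves the acid-stable aryl silyl ether (standard protection of a hydroxycinnamic acid).

Step 17
Reactants: 19 (1R,4R,5S,6S)-dauc-8-ene-4,6-diol; 22 (E)-3-[4-(tert-butyldimethylsilyloxy)phenyl]prop-2-enoic acid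
Product: 23 (1R,4R,5S,6S)-4-hydroxydauc-8-en-6-yl (E)-3-[4-(tert-butyldimethylsilyloxy)phenyl]prop-2-enoate
Conditions: DCC, DMAP, CH2Cl2, 20 °C
Reagents that add atoms: none
Why: Steglich esterification, in which the secondary equatorial 6α-hydroxyl should acylate while the tertiary C4 hydroxyl, flanked by the isopropyl group, stays free.

Step 18
Reactants: 23 (1R,4R,5S,6S)-4-hydroxydauc-8-en-6-yl (E)-3-[4-(tert-butyldimethylsilyloxy)phenyl]prop-2-enoate
Product: 24 (1R,4R,5S,6S)-4-hydroxydauc-8-en-6-yl (E)-3-(4-hydroxyphenyl)prop-2-enoate (CNP0265426.1)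
Conditions: Bu4NF, AcOH (1:1), THF, 0 °C
Reagents that add atoms: none
Why: Fluoride cleaves the aryl silyl ether quickly because phenoxide is a good leaving group on silicon, and the acetic acid buffer should keep the cinnamate ester and the tertiary alcohol intact.

**Compound list**

1 | 2,5-dimethylanisole | COc1cc(C)ccc1C | starting material
2 | 1-methoxy-2,5-dimethylcyclohexa-1,4-diene | COC1=C(C)CC=C(C)C1 | intermediate
3 | 7,7-dibromo-1-methoxy-3,6-dimethylbicyclo[4.1.0]hept-3-ene (racemic) | COC12CC(C)=CCC1(C)C2(Br)Br | intermediate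
4 | 2-bromo-3,6-dimethylcyclohepta-2,5-dien-1-one | CC1=CCC(C)=C(Br)C(=O)C1 | intermediate
5 | (R)-2-bromo-3,6-dimethylcyclohepta-2,5-dien-1-ol | CC1=CCC(C)=C(Br)[C@H](O)C1 | intermediate
6 | (R)-[(2-bromo-3,6-dimethylcyclohepta-2,5-dien-1-yl)oxy]triisopropylsilane | CC1=CCC(C)=C(Br)[C@H](O[Si](C(C)C)(C(C)C)C(C)C)C1 | intermediate
7 | 3-(trimethylsilyl)prop-2-yn-1-ol | C[Si](C)(C)C#CCO | starting material
8 | (E)-3-(trimethylsilyl)prop-2-en-1-ol | C[Si](C)(C)/C=C/CO | intermediate
9 | (E)-3-(trimethylsilyl)prop-2-enal | C[Si](C)(C)/C=C/C=O | intermediate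
10 | [(7R)-2,5-dimethyl-7-(triisopropylsilyloxy)cyclohepta-1,4-dien-1-yl]lithium | CC1=CCC(C)=C([Li])[C@H](O[Si](C(C)C)(C(C)C)C(C)C)C1 | intermediate
11 | (E)-1-[(7R)-2,5-dimethyl-7-(triisopropylsilyloxy)cyclohepta-1,4-dien-1-yl]-3-(trimethylsilyl)prop-2-en-1-ol (both carbinol epimers) | CC1=CCC(C)=C(C(O)/C=C/[Si](C)(C)C)[C@H](O[Si](C(C)C)(C(C)C)C(C)C)C1 | intermediate
12 | (E)-1-[(7R)-2,5-dimethyl-7-(triisopropylsilyloxy)cyclohepta-1,4-dien-1-yl]-3-(trimethylsilyl)prop-2-en-1-one | CC1=CCC(C)=C(C(=O)/C=C/[Si](C)(C)C)[C@H](O[Si](C(C)C)(C(C)C)C(C)C)C1 | intermediate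
13 | dichloroiron dienolate of 14 (C4–O–FeCl2, C4=C5, C2=C3) | CC1=CC[C@@]2(C)C=CC(O[Fe](Cl)Cl)=C2[C@H](O[Si](C(C)C)(C(C)C)C(C)C)C1 | intermediate
14 | (1S,5S,6R)-6-(triisopropylsilyloxy)-11,12,13-trinordauca-2,8-dien-4-one | CC1=CC[C@@]2(C)C=CC(=O)[C@@H]2[C@H](O[Si](C(C)C)(C(C)C)C(C)C)C1 | intermediate
15 | (1R,5S,6R)-6-(triisopropylsilyloxy)-11,12,13-trinordauc-8-en-4-one | CC1=CC[C@@]2(C)CCC(=O)[C@@H]2[C@H](O[Si](C(C)C)(C(C)C)C(C)C)C1 | intermediate
16 | (1R,4R,5S,6R)-6-(triisopropylsilyloxy)dauc-8-en-4-ol | CC1=CC[C@@]2(C)CC[C@@](O)(C(C)C)[C@@H]2[C@H](O[Si](C(C)C)(C(C)C)C(C)C)C1 | intermediate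
17 | (1R,4R,5S,6R)-dauc-8-ene-4,6-diol (4β,6β) | CC1=CC[C@@]2(C)CC[C@@](O)(C(C)C)[C@@H]2[C@H](O)C1 | intermediate
18 | (1R,4R,5R)-4-hydroxydauc-8-en-6-one | CC1=CC[C@@]2(C)CC[C@@](O)(C(C)C)[C@@H]2C(=O)C1 | intermediate
19 | (1R,4R,5S,6S)-dauc-8-ene-4,6-diol (4β,6α) | CC1=CC[C@@]2(C)CC[C@@](O)(C(C)C)[C@@H]2[C@@H](O)C1 | intermediate
20 | p-coumaric acid | OC(=O)/C=C/c1ccc(O)cc1 | starting material
21 | tert-butyldimethylsilyl (E)-3-[4-(tert-butyldimethylsilyloxy)phenyl]prop-2-enoate | CC(C)(C)[Si](C)(C)OC(=O)/C=C/c1ccc(O[Si](C)(C)C(C)(C)C)cc1 | intermediate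
22 | (E)-3-[4-(tert-butyldimethylsilyloxy)phenyl]prop-2-enoic acid | OC(=O)/C=C/c1ccc(O[Si](C)(C)C(C)(C)C)cc1 | intermediate
23 | (1R,4R,5S,6S)-4-hydroxydauc-8-en-6-yl (E)-3-[4-(tert-butyldimethylsilyloxy)phenyl]prop-2-enoate | CC1=CC[C@@]2(C)CC[C@@](O)(C(C)C)[C@@H]2[C@@H](OC(=O)/C=C/c2ccc(O[Si](C)(C)C(C)(C)C)cc2)C1 | intermediate
24 | (1R,4R,5S,6S)-4-hydroxydauc-8-en-6-yl (E)-3-(4-hydroxyphenyl)prop-2-enoate (CNP0265426.1) | CC1=CC[C@@]2(C)CC[C@@](O)(C(C)C)[C@@H]2[C@@H](OC(=O)/C=C/c2ccc(O)cc2)C1 | target

**Step count**

Total: 18 steps. Longest linear sequence: 15 steps (steps 1–5, 8–15, 17, 18, from 2,5-dimethylanisole).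

**Steps most likely to fail**

Step 10 (Nazarov closure). Bond formation at the fully substituted C1 may be slow enough for proton loss from C10 and migration of the ring alkenes to compete. Closure may also occur with the wrong sense of rotation, C5 may be protonated from the wrong face or epimerise to the cis fusion, or the silyl ether may be lost. The fallback builds the five-membered ring without a cationic step; it sets out from bromide 6 and comes back at ketone 15. Vinyllithium 10, made as in step 8, is quenched with DMF to give (7R)-2,5-dimethyl-7-(triisopropylsilyloxy)cyclohepta-1,4-diene-1-carbaldehyde F1. Copper-catalysed conjugate addition of vinylmagnesium bromide (CuBr·SMe2, Me3SiCl, THF, −78 °C, then mild acid), anti to the silyloxy group, should form quaternary C1 and give 2-ethenyl-2,5-dimethyl-7-(triisopropylsilyloxy)cyclohept-4-ene-1-carbaldehyde F2 (vinyl anti to the silyloxy group, formyl trans to vinyl, correctable by base at C5). Intramolecular hydroacylation of this 4-pentenal with [Rh(Ph2PCH2CH2PPh2)]ClO4 in CH2Cl2 then closes C4–C3 and should give 15.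

Step 12 (isopropyl addition). The hindered ketone may be enolised or reduced by β-hydride transfer instead of being attacked, the silyloxy group may be eliminated, or the nucleophile may come from the β face. The fallback sets out from 15 and comes back at 16. 2-Propenylmagnesium bromide with CeCl3 (THF, −78 °C), a smaller sp2 nucleophile without β-hydrogens, should give (1R,4S,5S,6R)-6-(triisopropylsilyloxy)dauca-8,11-dien-4-ol F3. Its 1,1-disubstituted alkene is then hydrogenated with H2 and RhCl(PPh3)3 in benzene, which should spare the trisubstituted C8=C9 alkene and give 16.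

Step 15 (directed reduction at C6). Acetate exchange at the hindered tertiary C4 hydroxyl may be too slow for hydride delivery, undirected attack from the α face would return 17, and ketone 18 may suffer retro-aldol cleavage or C5 epimerisation while it waits. The fallback inverts C6 without passing through the ketone; it sets out from diol 17 and comes back at ester 23. Mitsunobu esterification of 17 with acid 22 (PPh3, diisopropyl azodicarboxylate, toluene, 0 to 20 °C) should displace the activated 6β-oxygen with inversion and give 23 directly; no compound outside the list is made (F0).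

**Further compounds**

F1 | step 10 | (7R)-2,5-dimethyl-7-(triisopropylsilyloxy)cyclohepta-1,4-diene-1-carbaldehyde | CC1=CCC(C)=C(C=O)[C@H](O[Si](C(C)C)(C(C)C)C(C)C)C1
F2 | step 10 | 2-ethenyl-2,5-dimethyl-7-(triisopropylsilyloxy)cyclohept-4-ene-1-carbaldehyde (vinyl anti to silyloxy, formyl trans to vinyl) | CC1=CC[C@@](C)(C=C)[C@H](C=O)[C@H](O[Si](C(C)C)(C(C)C)C(C)C)C1
F3 | step 12 | (1R,4S,5S,6R)-6-(triisopropylsilyloxy)dauca-8,11-dien-4-ol | CC1=CC[C@@]2(C)CC[C@@](O)(C(C)=C)[C@@H]2[C@H](O[Si](C(C)C)(C(C)C)C(C)C)C1
F0 | step 15 | none | none
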